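The bicyclo[3.2.1]octane (C1 OMe bridgehead, C2 carbinol, C3=C4 enol ether, C5 allyl bridgehead, C6 methyl, C7 aryl, C8 ketone) is cut at C3–C4 and C5–C6. Quaternary C5 lies between C8, C6 and C4, and C4 adjoins oxygenated C3, so attack of a C4=C5 alkene on a C3 aldehyde creates a C5 cation that is quenched by shift of C6 from a silyloxy-bearing C8. One Lewis-acid operation closes ring C1–C2–C3–C4–C5–C8 and enlarges cyclobutane C8–C6–C7–C1 to cyclopentanone C1–C7–C6–C5–C8. The precursor is a 1-(penta-1,4-dien-2-yl)cyclobutyl triethylsilyl ether with a cis α-silyloxyacetaldehyde arm on C1, assembled by ketene–isoeugenol [2+2] and alkenyl addition.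

Key step: step 10

Remark: atom labels C1–C8 are those of the target bicycle and are kept for the monocyclic intermediates.
Remark: the C3 carbinol of compound 17 is drawn as the equatorial epimer expected from a chair-like closure; either epimer serves, because C3 is oxidised in step 11.

Step 1
Reactants: 1 (E)-isoeugenol
Product: 2 tert-butyl{2-methoxy-4-[(1E)-prop-1-en-1-yl]phenoxy}dimethylsilane
Conditions: TBSCl, imidazole, DMF, 0 °C → rt
Reagents that add atoms: tert-butyldimethylsilyl chloride, CC(C)(C)[Si](C)(C)Cl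
Why: Imidazole-promoted O-silylation of the phenol masks the acidic OH and keeps the styrene electron-rich enough for the ketene cycloaddition.

Step 2
Reactants: 3 methyl 3,4-O-isopropylidene-L-threonate
Product: 4 methyl (2R)-2-methoxy-2-[(4S)-2,2-dimethyl-1,3-dioxolan-4-yl]acetate
Conditions: MeI, Ag2O, MeCN, rt, dark
Reagents that add atoms: iodomethane, CI
Why: Purdie methylation etherifies the α-hydroxy ester without base, so the dioxolane carbon that becomes C2 is carried over unchanged from the chiral pool.

Step 3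
Reactants: 4 methyl (2R)-2-methoxy-2-[(4S)-2,2-dimethyl-1,3-dioxolan-4-yl]acetate
Product: 5 potassium (2R)-2-methoxy-2-[(4S)-2,2-dimethyl-1,3-dioxolan-4-yl]acetate
Conditions: KOH (1.0 equiv), MeOH/H2O, 0 °C → rt; evaporate, dry azeotropically (toluene)
Reagents that add atoms: potassium hydroxide, [K+].[OH-]
Why: Ester saponification with isolation as the dry potassium salt avoids acid contact with the acetonide, and epimerisation of the α-carbon would not matter because that carbon becomes the sp2 ketene carbon.

Step 4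
Reactants: 5 potassium (2R)-2-methoxy-2-[(4S)-2,2-dimethyl-1,3-dioxolan-4-yl]acetate; 2 tert-butyl{2-methoxy-4-[(1E)-prop-1-en-1-yl]phenoxy}dimethylsilane
Product: 8 (2R,3S,4R)-3-[4-(tert-butyldimethylsilyloxy)-3-methoxyphenyl]-2-[(4S)-2,2-dimethyl-1,3-dioxolan-4-yl]-2-methoxy-4-methylcyclobutan-1-one, via acid chloride 6 (not isolated), via methoxy(dioxolanyl)ketene 7 (not isolated)
Conditions: (COCl)2, pyridine (cat.), Et2O, 0 °C → rt, filter; then syringe-pump addition to 2 (3 equiv), Et3N, toluene, 90 °C
Reagents that add atoms: none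
Why: Dehydrochlorination gives the alkoxyketene, which should add to the electron-rich styrene in a thermal ketene–alkene [2+2] cycloaddition with the carbonyl carbon C8 bonding to the methyl-bearing carbon C6 and C1 to the benzylic carbon C7, the E-alkene giving trans aryl/methyl, the bulkier dioxolanyl group ending cis to the aryl group as is usual for unsymmetrical ketenes, and the C1–C7 bond forming on the π-face of C1 anti to the allylic dioxolane C–O bond with C2–H eclipsing the ketene axis (the normal preference of electrophiles towards π-systems carrying an allylic oxygen stereocentre), which sets C1, C6 and C7 in the required absolute sense.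

Step 5
Reactants: 9 2,3-dibromopropene
Product: 10 2-bromopenta-1,4-diene
Conditions: CH2=CHMgBr, CuI (5 mol %), THF, −20 → 0 °C
Reagents that add atoms: vinylmagnesium bromide, C=C[Mg]Br
Why: Copper-catalysed allylic substitution by the Grignard reagent takes place at the allylic C–Br bond only, the vinylic bromide being inert under these conditions.

Step 6
Reactants: 10 2-bromopenta-1,4-diene; 8 (2R,3S,4R)-3-[4-(tert-butyldimethylsilyloxy)-3-methoxyphenyl]-2-[(4S)-2,2-dimethyl-1,3-dioxolan-4-yl]-2-methoxy-4-methylcyclobutan-1-one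
Product: 13 (1S,2R,3S,4R)-3-[4-(tert-butyldimethylsilyloxy)-3-methoxyphenyl]-2-[(4S)-2,2-dimethyl-1,3-dioxolan-4-yl]-2-methoxy-4-methyl-1-(penta-1,4-dien-2-yl)cyclobutan-1-ol, via penta-1,4-dien-2-yllithium 11 (not isolated), via penta-1,4-dien-2-ylmagnesium bromide 12 (not isolated)
Conditions: 10, t-BuLi (2 equiv), Et2O, −78 °C; MgBr2·OEt2; then 8, CH2Cl2/Et2O, −78 → −40 °C; aq NH4Cl
Reagents that add atoms: none
Why: Chelation-controlled 1,2-addition of the alkenyl Grignard reagent to the strained ketone, in which magnesium bridging the C8 carbonyl and the C1 methoxy oxygen covers the face that also carries the C6 methyl group, should deliver the dienyl group anti to OMe and hence cis to the C2 side chain, the only arrangement from which C4 can later reach C3 (the C8 centre itself is consumed in step 10).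

Step 7
Reactants: 13 (1S,2R,3S,4R)-3-[4-(tert-butyldimethylsilyloxy)-3-methoxyphenyl]-2-[(4S)-2,2-dimethyl-1,3-dioxolan-4-yl]-2-methoxy-4-methyl-1-(penta-1,4-dien-2-yl)cyclobutan-1-ol
Product: 14 (1S,2R,3S,4R)-3-[4-(tert-butyldimethylsilyloxy)-3-methoxyphenyl]-2-[(1S)-1,2-dihydroxyethyl]-2-methoxy-4-methyl-1-(penta-1,4-dien-2-yl)cyclobutan-1-ol
Conditions: AcOH/H2O/THF (4:1:1), 35 °C
Reagents that add atoms: none
Why: Mild acetal hydrolysis frees the terminal diol under conditions that leave the aryl silyl ether intact and are too weakly acidic to protonate the 1,1-disubstituted alkene, so the alkenylcyclobutanol does not rearrange.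

Step 8
Reactants: 14 (1S,2R,3S,4R)-3-[4-(tert-butyldimethylsilyloxy)-3-methoxyphenyl]-2-[(1S)-1,2-dihydroxyethyl]-2-methoxy-4-methyl-1-(penta-1,4-dien-2-yl)cyclobutan-1-ol
Product: 15 tris(triethylsilyl) ether of 14 (C8–OSiEt3, C2–OSiEt3, C3–OSiEt3)
Conditions: Et3SiOTf (4 equiv), 2,6-lutidine, CH2Cl2, −78 → 0 °C
Reagents that add atoms: triethylsilyl trifluoromethanesulfonate, CC[Si](CC)(CC)OS(=O)(=O)C(F)(F)F
Why: Silyl triflate/lutidine silylation caps the primary, secondary and hindered tertiary hydroxyls in one operation, the tertiary C8 silyl ether being the future pinacol terminus and robust enough to survive the next step.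

Step 9
Reactants: 15 tris(triethylsilyl) ether of 14
Product: 16 (2R)-2-(triethylsilyloxy)acetaldehyde carrying at its C2 the cyclobutane carbon C1 (cyclobutane: C8 with OSiEt3 and penta-1,4-dien-2-yl; C6 with methyl; C7 with the silylated aryl group; C1 with OMe; dienyl, aldehyde arm and aryl on one face; C8–OSiEt3, OMe and methyl on the other)
Conditions: (COCl)2, DMSO, CH2Cl2, −78 → −35 °C; then Et3N, −78 → 0 °C
Reagents that add atoms: none
Why: Under Swern conditions a primary triethylsilyl ether is cleaved and oxidised directly to the aldehyde while secondary, tertiary and aryl silyl ethers persist (selective Swern oxidation of primary silyl ethers), so C3 is unveiled in one step at low temperature without epimerising C2.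

Step 10
Reactants: 16 the cyclobutyl α-silyloxy aldehyde described in step 9
Product: 17 5-allyl-7-[4-(tert-butyldimethylsilyloxy)-3-methoxyphenyl]-3-hydroxy-1-methoxy-6-methyl-2-(triethylsilyloxy)bicyclo[3.2.1]octan-8-one (C1, C2, C5, C6, C7 as in the target; 3-OH equatorial and trans to the 2-silyloxy group)
Conditions: SnCl4 (1.5 equiv), 2,6-di-tert-butyl-4-methylpyridine (0.2 equiv), CH2Cl2, −78 → −50 °C; aq NaHCO3
Reagents that add atoms: none
Why: SnCl4 activates the C3 aldehyde, the terminal alkene carbon C4 attacks C3, and the tertiary C5 cation that develops next to the silyloxy carbon C8 is quenched by 1,2-shift of C6 from C8 to C5, after which the silyl oxocarbenium ion loses Et3SiCl to leave the C8 ketone. This is a Prins cyclisation terminated by a pinacol shift, the known ring-enlarging reaction of 1-alkenylcycloalkanol silyl ethers, here helped by release of cyclobutane strain. Ring C1–C2–C3–C4–C5–C8 closes by a 6-endo attack with respect to the alkene through a chair-like transition state, while ring C1–C7–C6–C5–C8 arises by expansion of the four-membered ring through a suprafacial alkyl shift and not by a cyclisation. C5 is fixed by the tether, since the C2–C3–C4 bridge forces C4 and C2 onto the same face of the new five-membered ring and C6 migrates with retention, and C3 should carry an equatorial hydroxyl (tin-bound oxygen pseudo-equatorial), which is inconsequential. The step needs C6 and not C1 to migrate, which the electron-withdrawing methoxy group on C1 and the better overlap of the exocyclic C8–C6 bond with the empty C5 orbital secure; it needs the 1,1-disubstituted alkene and not the allyl alkene to react, which its higher nucleophilicity, the tertiary cation and six- against eight-membered closure secure; and it needs the alkene to outrun the electron-rich aryl ring and proton loss from the allylic CH2, for which the strain-releasing shift, the low temperature and the hindered base are relied upon.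

Step 11
Reactants: 17 the bicyclic hydroxy ketone of step 10
Product: 18 5-allyl-7-[4-(tert-butyldimethylsilyloxy)-3-methoxyphenyl]-1-methoxy-6-methyl-2-(triethylsilyloxy)bicyclo[3.2.1]octane-3,8-dione
Conditions: Dess–Martin periodinane, NaHCO3, CH2Cl2, rt
Reagents that add atoms: none
Why: Dess–Martin oxidation converts the hindered secondary C3 carbinol of either configuration into the ketone under buffered conditions that spare the silyl ethers, the alkene and the C2 stereocentre.

Step 12
Reactants: 18 the 3,8-dione of step 11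
Product: 19 5-allyl-7-[4-(tert-butyldimethylsilyloxy)-3-methoxyphenyl]-1,3-dimethoxy-6-methyl-2-(triethylsilyloxy)bicyclo[3.2.1]oct-3-en-8-one
Conditions: KN(SiMe3)2, THF, −78 °C; then Me2SO4, DMPU, −78 → −30 °C
Reagents that add atoms: dimethyl sulfate, COS(=O)(=O)OC
Why: Kinetic deprotonation of the α-silyloxy ketone should occur at the C4 methylene and not at oxygen-bearing C2 (C8 has no α-hydrogen), and the potassium enolate, whose carbon terminus is hindered by quaternary C5, is O-alkylated by the hard electrophile in a dipolar medium (enolate O-methylation) to give the C3=C4 methyl enol ether.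

Step 13
Reactants: 19 the bis-silylated enol ether of step 12
Product: 20 (1R,2S,5R,6R,7S)-2-hydroxy-7-(4-hydroxy-3-methoxyphenyl)-1,3-dimethoxy-6-methyl-5-(prop-2-en-1-yl)bicyclo[3.2.1]oct-3-en-8-one
Conditions: Bu4NF, AcOH (1:1), THF, 0 °C → rt
Reagents that add atoms: none
Why: Fluoride-mediated desilylation removes the aryl tert-butyldimethylsilyl ether and the secondary triethylsilyl ether together, the acetic acid buffer guarding the β-hydroxy ketone against retro-aldol cleavage without hydrolysing the enol ether.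

Compound list
1 | (E)-isoeugenol | C/C=C/c1ccc(O)c(OC)c1 | starting material
2 | tert-butyl{2-methoxy-4-[(1E)-prop-1-en-1-yl]phenoxy}dimethylsilane | C/C=C/c1ccc(O[Si](C)(C)C(C)(C)C)c(OC)c1 | intermediate
3 | methyl 3,4-O-isopropylidene-L-threonate, methyl (2R)-2-hydroxy-2-[(4S)-2,2-dimethyl-1,3-dioxolan-4-yl]acetate | COC(=O)[C@H](O)[C@@H]1COC(C)(C)O1 | starting material
4 | methyl (2R)-2-methoxy-2-[(4S)-2,2-dimethyl-1,3-dioxolan-4-yl]acetate | COC(=O)[C@H](OC)[C@@H]1COC(C)(C)O1 | intermediate
5 | potassium (2R)-2-methoxy-2-[(4S)-2,2-dimethyl-1,3-dioxolan-4-yl]acetate | [K+].[O-]C(=O)[C@H](OC)[C@@H]1COC(C)(C)O1 | intermediate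
6 | (2R)-2-methoxy-2-[(4S)-2,2-dimethyl-1,3-dioxolan-4-yl]acetyl chloride | ClC(=O)[C@H](OC)[C@@H]1COC(C)(C)O1 | intermediate
7 | 2-[(4S)-2,2-dimethyl-1,3-dioxolan-4-yl]-2-methoxyethen-1-one (ketene) | COC(=C=O)[C@@H]1COC(C)(C)O1 | intermediate
8 | (2R,3S,4R)-3-[4-(tert-butyldimethylsilyloxy)-3-methoxyphenyl]-2-[(4S)-2,2-dimethyl-1,3-dioxolan-4-yl]-2-methoxy-4-methylcyclobutan-1-one; aryl trans to methyl, cis to dioxolanyl | O=C1[C@H](C)[C@@H](c2ccc(O[Si](C)(C)C(C)(C)C)c(OC)c2)[C@@]1(OC)[C@@H]3COC(C)(C)O3 | intermediate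
9 | 2,3-dibromopropene | C=C(Br)CBr | starting material
10 | 2-bromopenta-1,4-diene | C=CCC(Br)=C | intermediate
11 | penta-1,4-dien-2-yllithium | [Li]C(=C)CC=C | intermediate
12 | penta-1,4-dien-2-ylmagnesium bromide | Br[Mg]C(=C)CC=C | intermediate
13 | (1S,2R,3S,4R)-3-[4-(tert-butyldimethylsilyloxy)-3-methoxyphenyl]-2-[(4S)-2,2-dimethyl-1,3-dioxolan-4-yl]-2-methoxy-4-methyl-1-(penta-1,4-dien-2-yl)cyclobutan-1-ol; dienyl cis to dioxolanyl and aryl, OH cis to OMe and methyl | C=CCC(=C)[C@@]1(O)[C@H](C)[C@@H](c2ccc(O[Si](C)(C)C(C)(C)C)c(OC)c2)[C@@]1(OC)[C@@H]3COC(C)(C)O3 | intermediate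
14 | (1S,2R,3S,4R)-3-[4-(tert-butyldimethylsilyloxy)-3-methoxyphenyl]-2-[(1S)-1,2-dihydroxyethyl]-2-methoxy-4-methyl-1-(penta-1,4-dien-2-yl)cyclobutan-1-ol | C=CCC(=C)[C@@]1(O)[C@H](C)[C@@H](c2ccc(O[Si](C)(C)C(C)(C)C)c(OC)c2)[C@@]1(OC)[C@@H](O)CO | intermediate
15 | tris(triethylsilyl) ether of 14 | C=CCC(=C)[C@@]1(O[Si](CC)(CC)CC)[C@H](C)[C@@H](c2ccc(O[Si](C)(C)C(C)(C)C)c(OC)c2)[C@@]1(OC)[C@@H](O[Si](CC)(CC)CC)CO[Si](CC)(CC)CC | intermediate
16 | (2R)-2-(triethylsilyloxy)-2-[3-aryl-2-methoxy-4-methyl-1-(penta-1,4-dien-2-yl)-1-(triethylsilyloxy)cyclobutan-2-yl]acetaldehyde, aryl = 4-(tert-butyldimethylsilyloxy)-3-methoxyphenyl; ring configuration as in 13 (cascade precursor) | C=CCC(=C)[C@@]1(O[Si](CC)(CC)CC)[C@H](C)[C@@H](c2ccc(O[Si](C)(C)C(C)(C)C)c(OC)c2)[C@@]1(OC)[C@@H](O[Si](CC)(CC)CC)C=O | intermediate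
17 | 5-allyl-7-[4-(tert-butyldimethylsilyloxy)-3-methoxyphenyl]-3-hydroxy-1-methoxy-6-methyl-2-(triethylsilyloxy)bicyclo[3.2.1]octan-8-one; C1, C2, C5, C6, C7 as in the target, 3-OH equatorial | C=CC[C@@]12C[C@@H](O)[C@H](O[Si](CC)(CC)CC)[C@@](OC)(C1=O)[C@H](c1ccc(O[Si](C)(C)C(C)(C)C)c(OC)c1)[C@H]2C | intermediate
18 | 5-allyl-7-[4-(tert-butyldimethylsilyloxy)-3-methoxyphenyl]-1-methoxy-6-methyl-2-(triethylsilyloxy)bicyclo[3.2.1]octane-3,8-dione | C=CC[C@@]12CC(=O)[C@H](O[Si](CC)(CC)CC)[C@@](OC)(C1=O)[C@H](c1ccc(O[Si](C)(C)C(C)(C)C)c(OC)c1)[C@H]2C | intermediate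
19 | 5-allyl-7-[4-(tert-butyldimethylsilyloxy)-3-methoxyphenyl]-1,3-dimethoxy-6-methyl-2-(triethylsilyloxy)bicyclo[3.2.1]oct-3-en-8-one | C=CC[C@@]12C=C(OC)[C@H](O[Si](CC)(CC)CC)[C@@](OC)(C1=O)[C@H](c1ccc(O[Si](C)(C)C(C)(C)C)c(OC)c1)[C@H]2C | intermediate
20 | (1R,2S,5R,6R,7S)-2-hydroxy-7-(4-hydroxy-3-methoxyphenyl)-1,3-dimethoxy-6-methyl-5-(prop-2-en-1-yl)bicyclo[3.2.1]oct-3-en-8-one | C=CC[C@@]12C=C(OC)[C@H](O)[C@@](OC)(C1=O)[C@H](c1ccc(O)c(OC)c1)[C@H]2C | target

Total step count: 13. Longest linear sequence: 11 steps (3 → 4 → 5 → 8 → 13 → 14 → 15 → 16 → 17 → 18 → 19 → 20; steps 1 and 5 are side branches).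

Steps most likely to fail

Step 6. What may go wrong is reversed facial selectivity: the dienyl group may enter anti to the bulky dioxolanyl group and the aryl ring instead of anti to the methoxy group, which would place C5 and C2 on opposite faces and block the six-membered closure. The fallback sets out from 8 and returns at 13. The addition is run for steric control (alkenyllithium 11, THF, −78 °C) to give the C8-epimeric cyclobutanol F1. SOCl2/pyridine (Et2O, −20 °C) converts this tertiary allylic alcohol, with allylic transposition, into the primary allylic chloride F2, an alkylidenecyclobutane of either alkene geometry. PhSeNa (from PhSeSePh and NaBH4, EtOH) gives the allylic phenyl selenide F3. Oxidation (H2O2, pyridine, CH2Cl2, −20 °C → rt) then triggers the selenoxide [2,3]-sigmatropic shift, and hydrolysis of the selenenate restores the penta-1,4-dien-2-yl group and the tertiary alcohol. The oxygen now enters from the face that the carbon nucleophile had preferred, so the hydroxyl ends cis to OMe and the dienyl group cis to the side chain, which is 13.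

Step 4. What may go wrong is oligomerisation of the free alkoxyketene outrunning its addition to the 1,2-disubstituted styrene, with erosion of facial control at the temperature needed. The fallback sets out from 2 and returns at 8; it generates the same ketene on chromium, where it cannot dimerise and reacts at room temperature. Commercial methyl (4S)-2,2-dimethyl-1,3-dioxolane-4-carboxylate F4 is saponified (KOH, MeOH) to the potassium carboxylate F5 and converted with (COCl)2 into the acid chloride F6. Acylation of K2Cr(CO)5 (from Cr(CO)6 and KC8, THF, −78 °C) and O-methylation with Me3OBF4 give the chromium methoxycarbene complex F7, which is handled without base to keep the α-stereocentre. Irradiation with visible light under CO in MeCN with excess 2 inserts CO to the metal-bound methoxy(dioxolanyl)ketene, whose [2+2] cycloaddition (the known photochemical cyclobutanone synthesis from chromium alkoxycarbene complexes and alkenes) follows the same regio- and stereochemical rules and gives 8.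

Step 10. What may go wrong is capture of the activated aldehyde by the electron-rich aryl ring (Friedel–Crafts hydroxyalkylation at the ring carbon para to OMe) in competition with the alkene. The fallback sets out from 15 and returns at 17; it runs the same cascade on a deactivated arene. Selective cleavage of the aryl silyl ether (Cs2CO3, DMF/H2O, rt) gives the phenol F8, and BzCl/Et3N/DMAP gives the aryl benzoate F9. Swern unmasking as in step 9 gives the aldehyde F10, and SnCl4 as in step 10 gives the bicyclic benzoate F11, the acyloxy group meta to the reacting ring carbon lowering its nucleophilicity. K2CO3/MeOH (0 °C) then frees the phenol F12, and TBSCl/imidazole (0 °C), which silylates the phenol in preference to the hindered C3 carbinol, gives 17.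

Further compounds
F1 | step 6 | (1R,2R,3S,4R)-3-[4-(tert-butyldimethylsilyloxy)-3-methoxyphenyl]-2-[(4S)-2,2-dimethyl-1,3-dioxolan-4-yl]-2-methoxy-4-methyl-1-(penta-1,4-dien-2-yl)cyclobutan-1-ol (C8 epimer of 13) | C=CCC(=C)[C@]1(O)[C@H](C)[C@@H](c2ccc(O[Si](C)(C)C(C)(C)C)c(OC)c2)[C@@]1(OC)[C@@H]3COC(C)(C)O3
F2 | step 6 | 1-[1-chloropent-4-en-2-ylidene]cyclobutane analogue of 13 (C8=C5 alkene, C4 as CH2Cl, either alkene geometry; C1, C2, C6, C7 as in 13) | ClCC(CC=C)=C1[C@H](C)[C@@H](c2ccc(O[Si](C)(C)C(C)(C)C)c(OC)c2)[C@@]1(OC)[C@@H]3COC(C)(C)O3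
F3 | step 6 | allylic phenyl selenide corresponding to F2 (C4 as CH2SePh) | C=CCC(C[Se]c4ccccc4)=C1[C@H](C)[C@@H](c2ccc(O[Si](C)(C)C(C)(C)C)c(OC)c2)[C@@]1(OC)[C@@H]3COC(C)(C)O3
F4 | step 4 | methyl (4S)-2,2-dimethyl-1,3-dioxolane-4-carboxylate (purchased) | COC(=O)[C@@H]1COC(C)(C)O1
F5 | step 4 | potassium (4S)-2,2-dimethyl-1,3-dioxolane-4-carboxylate | [K+].[O-]C(=O)[C@@H]1COC(C)(C)O1
F6 | step 4 | (4S)-2,2-dimethyl-1,3-dioxolane-4-carbonyl chloride | ClC(=O)[C@@H]1COC(C)(C)O1
F7 | step 4 | pentacarbonyl{[(4S)-2,2-dimethyl-1,3-dioxolan-4-yl](methoxy)methylidene}chromium | COC([C@@H]1COC(C)(C)O1)=[Cr](=C=O)(=C=O)(=C=O)(=C=O)=C=O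
F8 | step 10 | phenol obtained from 15 by loss of the aryl silyl group (three triethylsilyl ethers retained) | C=CCC(=C)[C@@]1(O[Si](CC)(CC)CC)[C@H](C)[C@@H](c2ccc(O)c(OC)c2)[C@@]1(OC)[C@@H](O[Si](CC)(CC)CC)CO[Si](CC)(CC)CC
F9 | step 10 | aryl benzoate of F8 | C=CCC(=C)[C@@]1(O[Si](CC)(CC)CC)[C@H](C)[C@@H](c2ccc(OC(=O)c4ccccc4)c(OC)c2)[C@@]1(OC)[C@@H](O[Si](CC)(CC)CC)CO[Si](CC)(CC)CC
F10 | step 10 | aryl benzoate analogue of aldehyde 16 | C=CCC(=C)[C@@]1(O[Si](CC)(CC)CC)[C@H](C)[C@@H](c2ccc(OC(=O)c4ccccc4)c(OC)c2)[C@@]1(OC)[C@@H](O[Si](CC)(CC)CC)C=O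
F11 | step 10 | aryl benzoate analogue of bicyclic hydroxy ketone 17 | C=CC[C@@]12C[C@@H](O)[C@H](O[Si](CC)(CC)CC)[C@@](OC)(C1=O)[C@H](c1ccc(OC(=O)c3ccccc3)c(OC)c1)[C@H]2C
F12 | step 10 | free phenol analogue of 17 | C=CC[C@@]12C[C@@H](O)[C@H](O[Si](CC)(CC)CC)[C@@](OC)(C1=O)[C@H](c1ccc(O)c(OC)c1)[C@H]2C
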